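**Retrosynthetic overview**
- The plan rests on ring B (C5–C10) of 15-acetoxylabd-8(17)-en-18-oic acid: it meets ring A at quaternary C10, whose methyl C20 can arise from a methylene, carries the side chain on C9 and the exocyclic carbon C17 on C8.
- Ring B is made last: C9–C10 and C7–C8 are cut together to the ring A aldehyde 15 (C10 methylene) and the side-chain enal 21; the 7-hydroxy-17-oxo product 23 is taken to the C8=C17 alkene by dehydration, 1,2-reduction and diazene transposition.
- Ring A is made first: an enantioselective Diels–Alder reaction of silyloxydiene 6 with the (E)-enal ester 4 sets C4 and C5; then C7 is added by a one-carbon Wittig reaction, C10 becomes a ketone and is methylenated (C20).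
- Side chain: (S)-citronellol supplies C11–C16 with (13S); ozonolysis and a two-carbon Wittig reaction give enal 21.
- The C18 carboxyl is carried as its tert-butyl ester, because a methyl ester at this neopentyl position could not be cleaved at the end without loss of the C15 acetate.

Key step: step 15

Remarks: Labdane numbering is used throughout (ring A = C1–C5, C10; ring B = C5–C10). Ylide 2 is taken as purchasable; it is otherwise made from tert-butyl 2-bromopropanoate and PPh3. The configuration at C10 in 7–12 and at C7/C8 in 23–24 is drawn as the expected isomer and is erased later.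

**Route**

Step 1
Reactants: 1 2,2-dimethoxyacetaldehyde; 2 tert-butyl 2-(triphenyl-λ5-phosphanylidene)propanoate
Product: 3 tert-butyl (2E)-4,4-dimethoxy-2-methylbut-2-enoate
Conditions: CH2Cl2, rt (1 as its commercial aqueous solution)
Reagents that add atoms: none
Why: Wittig reaction of a stabilised α-methyl ylide, which should place the ester trans to the acetal carbon and so give the (E)-trisubstituted enoate.

Step 2
Reactants: 3 tert-butyl (2E)-4,4-dimethoxy-2-methylbut-2-enoate
Product: 4 tert-butyl (2E)-2-methyl-4-oxobut-2-enoate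
Conditions: Amberlyst 15, acetone–H2O, rt
Reagents that add atoms: water, O
Why: Acid-catalysed acetal hydrolysis under conditions that spare the tert-butyl ester; the (E)-isomer (formyl trans to ester) is also the thermodynamic one.

Step 3
Reactants: 5 (2E)-but-2-enal
Product: 6 (1E)-1-[(tert-butyldimethylsilyl)oxy]buta-1,3-diene
Conditions: TBSOTf, Et3N, Et2O, 0 °C → rt
Reagents that add atoms: tert-butyldimethylsilyl trifluoromethanesulfonate, CC(C)(C)[Si](C)(C)OS(=O)(=O)C(F)(F)F
Why: Silyl dienol ether formation (O-silylation, then γ-deprotonation by the amine) should give mainly the (E)-diene, the only isomer that reaches the s-cis form used in step 4.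

Step 4
Reactants: 4 tert-butyl (2E)-2-methyl-4-oxobut-2-enoate; 6 (1E)-1-[(tert-butyldimethylsilyl)oxy]buta-1,3-diene
Product: 7 tert-butyl (1R,5R,6S)-5-[(tert-butyldimethylsilyl)oxy]-6-formyl-1-methylcyclohex-3-ene-1-carboxylate
Conditions: (S)-1-(2-methylphenyl)-3,3-diphenyltetrahydro-1H,3H-pyrrolo[1,2-c][1,3,2]oxazaborole·HN(SO2CF3)2 (20 mol%), CH2Cl2, −78 → −40 °C
Reagents that add atoms: none
Why: Enantioselective Diels–Alder reaction under a chiral oxazaborolidinium Lewis acid bound to the formyl group of 4: the free diene terminus bonds to the β-carbon (C4) and the silyloxy terminus to C5, the (E)-geometry of 4 is carried over so that the C5 formyl group is cis to the C4 methyl, the (S)-catalyst is chosen on the formyl C–H···O binding model to leave the Re face of C5 open, and the endo rule places the silyloxy group cis to the formyl group at a centre (C10) that is erased in step 9.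

Step 5
Reactants: 7 tert-butyl (1R,5R,6S)-5-[(tert-butyldimethylsilyl)oxy]-6-formyl-1-methylcyclohex-3-ene-1-carboxylate; 8 (methoxymethyl)triphenylphosphonium chloride
Product: 9 tert-butyl (1R,5R,6S)-5-[(tert-butyldimethylsilyl)oxy]-6-(2-methoxyethenyl)-1-methylcyclohex-3-ene-1-carboxylate (E/Z mixture)
Conditions: 8, KN(SiMe3)2, THF, 0 °C; then 7, −78 → 0 °C
Reagents that add atoms: none
Why: Wittig one-carbon homologation with the non-stabilised methoxymethylene ylide, which should add to the aldehyde faster than it enolises it, so that C5 is kept and the β-silyloxy group is not eliminated.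

Step 6
Reactants: 9 tert-butyl (1R,5R,6S)-5-[(tert-butyldimethylsilyl)oxy]-6-(2-methoxyethenyl)-1-methylcyclohex-3-ene-1-carboxylate
Product: 10 tert-butyl (1R,5R,6S)-5-[(tert-butyldimethylsilyl)oxy]-6-(2,2-dimethoxyethyl)-1-methylcyclohex-3-ene-1-carboxylate
Conditions: MeOH, pyridinium p-toluenesulfonate (cat.), rt
Reagents that add atoms: methanol, CO
Why: Acid-catalysed addition of methanol to the enol ether (acetalisation through the oxocarbenium ion) masks C7 as a dimethyl acetal while the secondary silyl ether and the tert-butyl ester should stay intact.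

Step 7
Reactants: 10 tert-butyl (1R,5R,6S)-5-[(tert-butyldimethylsilyl)oxy]-6-(2,2-dimethoxyethyl)-1-methylcyclohex-3-ene-1-carboxylate
Product: 11 tert-butyl (1R,2S,3R)-3-[(tert-butyldimethylsilyl)oxy]-2-(2,2-dimethoxyethyl)-1-methylcyclohexane-1-carboxylate
Conditions: H2 (1 atm), Pd/C, EtOAc, trace Et3N, rt
Reagents that add atoms: none
Why: Heterogeneous catalytic hydrogenation of the only alkene (C1=C2, cis-disubstituted); no stereocentre is formed and the acetal, silyl ether and ester are inert.

Step 8
Reactants: 11 tert-butyl (1R,2S,3R)-3-[(tert-butyldimethylsilyl)oxy]-2-(2,2-dimethoxyethyl)-1-methylcyclohexane-1-carboxylate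
Product: 12 tert-butyl (1R,2S,3R)-2-(2,2-dimethoxyethyl)-3-hydroxy-1-methylcyclohexane-1-carboxylate
Conditions: Bu4NF, THF, rt
Reagents that add atoms: none
Why: Fluoride-mediated desilylation of the secondary silyl ether; acetal and tert-butyl ester do not react.

Step 9
Reactants: 12 tert-butyl (1R,2S,3R)-2-(2,2-dimethoxyethyl)-3-hydroxy-1-methylcyclohexane-1-carboxylate
Product: 13 tert-butyl (1R,2S)-2-(2,2-dimethoxyethyl)-1-methyl-3-oxocyclohexane-1-carboxylate
Conditions: Dess–Martin periodinane, pyridine, CH2Cl2, rt
Reagents that add atoms: none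
Why: Dess–Martin oxidation under buffered, near-neutral conditions gives the C10 ketone without enolisation toward C5, so the C4/C5 relationship set in step 4 is kept.

Step 10
Reactants: 13 tert-butyl (1R,2S)-2-(2,2-dimethoxyethyl)-1-methyl-3-oxocyclohexane-1-carboxylate
Product: 14 tert-butyl (1R,2R)-2-(2,2-dimethoxyethyl)-1-methyl-3-methylidenecyclohexane-1-carboxylate
Conditions: Cp2TiMe2, toluene, 65 °C, dark
Reagents that add atoms: dimethyltitanocene, [CH3-].[CH3-].[Ti+4].c1cc[cH-]c1.c1cc[cH-]c1
Why: Petasis methylenation: the non-basic titanium methylidene olefinates the hindered, enolisable ketone without epimerising C5, and the tert-butyl ester on a quaternary carbon is too hindered to react.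

Step 11
Reactants: 14 tert-butyl (1R,2R)-2-(2,2-dimethoxyethyl)-1-methyl-3-methylidenecyclohexane-1-carboxylate
Product: 15 tert-butyl (1R,2R)-1-methyl-3-methylidene-2-(2-oxoethyl)cyclohexane-1-carboxylate
Conditions: pyridinium p-toluenesulfonate, acetone–H2O, 45 °C
Reagents that add atoms: water, O
Why: Mild acetal hydrolysis with an acid too weak to protonate the 1,1-disubstituted alkene, to cleave the tert-butyl ester or to start a carbonyl-ene closure of the new aldehyde onto C20.

Step 12
Reactants: 16 (S)-citronellol
Product: 17 (S)-citronellyl acetate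
Conditions: Ac2O, pyridine, 4-(dimethylamino)pyridine (cat.), CH2Cl2, rt
Reagents that add atoms: acetic anhydride, CC(=O)OC(C)=O
Why: Acylation of the primary alcohol installs the C15 acetate of the target; C13 is untouched.

Step 13
Reactants: 17 (S)-citronellyl acetate
Product: 19 (3S)-3-methyl-6-oxohexyl acetate, via ozonide 18 (not isolated)
Conditions: O3, CH2Cl2, −78 °C; then PPh3, −78 °C → rt
Reagents that add atoms: ozone, [O-][O+]=O
Why: Ozonolysis of the only alkene with reductive work-up gives the aldehyde (C9 of the target) and acetone; the stereocentre is remote.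

Step 14
Reactants: 19 (3S)-3-methyl-6-oxohexyl acetate; 20 2-(triphenyl-λ5-phosphanylidene)acetaldehyde
Product: 21 (2E,6S)-8-acetoxy-6-methyloct-2-enal
Conditions: toluene, 70 °C (1.1 equiv of 20)
Reagents that add atoms: none
Why: Wittig reaction of the stabilised formylmethylene ylide should give the (E)-enal; the saturated aldehyde reacts faster than the enal product, which limits a second olefination.

Step 15
Reactants: 15 tert-butyl (1R,2R)-1-methyl-3-methylidene-2-(2-oxoethyl)cyclohexane-1-carboxylate; 21 (2E,6S)-8-acetoxy-6-methyloct-2-enal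
Product: 23 tert-butyl 15-acetoxy-7β-hydroxy-17-oxolabdan-18-oate (5α-H, 8β-H, 9α-H, 10β-methyl, 13S), via C8 enolate 22 (not isolated)
Conditions: Fe(acac)3 (30 mol%), PhSiH3 (2.5 equiv), 21 (2 equiv), EtOH–ethylene glycol, 0 °C → rt
Reagents that add atoms: none
Why: PhSiH3 and EtOH convert Fe(acac)3 into a hydride of trivalent iron that gives a hydrogen atom to the methylene carbon of 15 (it becomes C20), the tertiary C10 radical adds to C9 of enal 21, and divalent iron reduces the α-formyl radical to the C8 enolate 22, which closes ring B by a 6-(enolexo)-exo-trig aldol addition onto the C7 aldehyde, so that C9–C10 and C7–C8 form in one operation. The closest known reaction type is the iron-hydride hydrogen-atom-transfer conjugate addition of alkenes to enals and enones and its radical–polar crossover annulation variant with aldehyde-bearing alkenes. C10: ring A should react through the chair with the C6 arm equatorial and the C19 methyl axial, so the axial face of the radical is blocked by the syn-axial methyl and the enal is taken up on the equatorial face trans to the arm, which gives the trans ring fusion. C9: in the staggered approach the hydrogen on C9 should take the inner sector between C1 and C5, the chain carbon C11 the open sector between C1 and C20, and C8 the place next to C5 from which it closes the ring; this gives 9α-H but is the least secure element. C7 and C8 arise in the aldol closure, are drawn with both groups equatorial and are erased in steps 16 to 18. The step needs hydrogen-atom transfer to the electron-rich 1,1-disubstituted alkene and not to the enal, and an enolate only at C8; the first follows from the polarity of the two alkenes and the second from the regiospecific origin of the enolate.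

Step 16
Reactants: 23 tert-butyl 15-acetoxy-7β-hydroxy-17-oxolabdan-18-oate
Product: 25 tert-butyl 15-acetoxy-17-oxolabd-7-en-18-oate (5α-H, 9α-H, 10β-methyl, 13S), via mesylate 24 (not isolated)
Conditions: MsCl, Et3N, CH2Cl2, 0 °C; then DBU, rt
Reagents that add atoms: none
Why: Mesylation and E1cB elimination of the β-sulfonyloxy aldehyde give the conjugated C7=C8 enal from either C7/C8 diastereomer; C9–H is not acidic in this cross-conjugated position and should keep its configuration.

Step 17
Reactants: 25 tert-butyl 15-acetoxy-17-oxolabd-7-en-18-oate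
Product: 26 tert-butyl 15-acetoxy-17-hydroxylabd-7-en-18-oate (5α-H, 9α-H, 10β-methyl, 13S)
Conditions: NaBH4, CeCl3·7H2O, MeOH, −20 → 0 °C
Reagents that add atoms: none
Why: Luche reduction should give clean 1,2-reduction of the enal to the primary allylic alcohol while the acetate and the tert-butyl ester survive the short, cold exposure.

Step 18
Reactants: 26 tert-butyl 15-acetoxy-17-hydroxylabd-7-en-18-oate
Product: 29 tert-butyl 15-acetoxylabd-8(17)-en-18-oate (5α-H, 9α-H, 10β-methyl, 13S), via sulfonylhydrazine 27 (not isolated), via allylic diazene 28 (not isolated)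
Conditions: 2-nitrobenzenesulfonohydrazide, PPh3, diethyl azodicarboxylate, N-methylmorpholine, −30 °C → rt
Reagents that add atoms: none
Why: Myers reductive 1,3-transposition: Mitsunobu N-alkylation of the sulfonylhydrazide at the primary allylic carbinol, loss of the sulfinic acid to the monoalkyl diazene and retro-ene loss of N2 deliver hydrogen to C7 and place the alkene at C8=C17; C9 is not involved.

Step 19
Reactants: 29 tert-butyl 15-acetoxylabd-8(17)-en-18-oate
Product: 31 (4R,5R,9S,10R,13S)-15-acetoxylabd-8(17)-en-18-oic acid, via trimethylsilyl ester 30 (not isolated)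
Conditions: Me3SiOTf, 2,6-lutidine, CH2Cl2, 0 °C → rt; then pH 5 aqueous buffer
Reagents that add atoms: none
Why: Silyl triflate-mediated cleavage of the tert-butyl ester (loss of 2-methylpropene, then hydrolysis of the silyl ester) under amine-buffered conditions that should neither move the exocyclic alkene into the ring nor touch the primary acetate.

**Compound list**
1 | 2,2-dimethoxyacetaldehyde | COC(OC)C=O | starting material
2 | tert-butyl 2-(triphenyl-λ5-phosphanylidene)propanoate | CC(C(=O)OC(C)(C)C)=P(c1ccccc1)(c1ccccc1)c1ccccc1 | starting material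
3 | tert-butyl (2E)-4,4-dimethoxy-2-methylbut-2-enoate | COC(OC)/C=C(\C)C(=O)OC(C)(C)C | intermediate
4 | tert-butyl (2E)-2-methyl-4-oxobut-2-enoate | O=C/C=C(\C)C(=O)OC(C)(C)C | intermediate
5 | (2E)-but-2-enal | C/C=C/C=O | starting material
6 | (1E)-1-[(tert-butyldimethylsilyl)oxy]buta-1,3-diene | C=C/C=C/O[Si](C)(C)C(C)(C)C | intermediate
7 | tert-butyl (1R,5R,6S)-5-[(tert-butyldimethylsilyl)oxy]-6-formyl-1-methylcyclohex-3-ene-1-carboxylate | O=C[C@@H]1[C@H](O[Si](C)(C)C(C)(C)C)C=CC[C@@]1(C)C(=O)OC(C)(C)C | intermediate
8 | (methoxymethyl)triphenylphosphonium chloride | COC[P+](c1ccccc1)(c1ccccc1)c1ccccc1.[Cl-] | starting material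
9 | tert-butyl (1R,5R,6S)-5-[(tert-butyldimethylsilyl)oxy]-6-(2-methoxyethenyl)-1-methylcyclohex-3-ene-1-carboxylate (E/Z mixture) | COC=C[C@@H]1[C@H](O[Si](C)(C)C(C)(C)C)C=CC[C@@]1(C)C(=O)OC(C)(C)C | intermediate
10 | tert-butyl (1R,5R,6S)-5-[(tert-butyldimethylsilyl)oxy]-6-(2,2-dimethoxyethyl)-1-methylcyclohex-3-ene-1-carboxylate | COC(OC)C[C@@H]1[C@H](O[Si](C)(C)C(C)(C)C)C=CC[C@@]1(C)C(=O)OC(C)(C)C | intermediate
11 | tert-butyl (1R,2S,3R)-3-[(tert-butyldimethylsilyl)oxy]-2-(2,2-dimethoxyethyl)-1-methylcyclohexane-1-carboxylate | COC(OC)C[C@@H]1[C@H](O[Si](C)(C)C(C)(C)C)CCC[C@@]1(C)C(=O)OC(C)(C)C | intermediate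
12 | tert-butyl (1R,2S,3R)-2-(2,2-dimethoxyethyl)-3-hydroxy-1-methylcyclohexane-1-carboxylate | COC(OC)C[C@@H]1[C@H](O)CCC[C@@]1(C)C(=O)OC(C)(C)C | intermediate
13 | tert-butyl (1R,2S)-2-(2,2-dimethoxyethyl)-1-methyl-3-oxocyclohexane-1-carboxylate | COC(OC)C[C@@H]1C(=O)CCC[C@@]1(C)C(=O)OC(C)(C)C | intermediate
14 | tert-butyl (1R,2R)-2-(2,2-dimethoxyethyl)-1-methyl-3-methylidenecyclohexane-1-carboxylate | COC(OC)C[C@@H]1C(=C)CCC[C@@]1(C)C(=O)OC(C)(C)C | intermediate
15 | tert-butyl (1R,2R)-1-methyl-3-methylidene-2-(2-oxoethyl)cyclohexane-1-carboxylate (ring A donor) | O=CC[C@@H]1C(=C)CCC[C@@]1(C)C(=O)OC(C)(C)C | intermediate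
16 | (S)-citronellol, (3S)-3,7-dimethyloct-6-en-1-ol | OCC[C@@H](C)CCC=C(C)C | starting material
17 | (S)-citronellyl acetate, (3S)-3,7-dimethyloct-6-en-1-yl acetate | CC(=O)OCC[C@@H](C)CCC=C(C)C | intermediate
18 | (3S)-5-(5,5-dimethyl-1,2,4-trioxolan-3-yl)-3-methylpentyl acetate (ozonide, epimers at the trioxolane carbon) | CC(=O)OCC[C@@H](C)CCC1OOC(C)(C)O1 | intermediate
19 | (3S)-3-methyl-6-oxohexyl acetate | CC(=O)OCC[C@@H](C)CCC=O | intermediate
20 | 2-(triphenyl-λ5-phosphanylidene)acetaldehyde | O=CC=P(c1ccccc1)(c1ccccc1)c1ccccc1 | starting material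
21 | (2E,6S)-8-acetoxy-6-methyloct-2-enal | O=C/C=C/CC[C@H](C)CCOC(C)=O | intermediate
22 | C8 enolate of the conjugate adduct (C9–C10 bond formed, ring B open, C7 aldehyde free; shown as the free enolate anion) | [O-]C=C[C@H](CC[C@H](C)CCOC(C)=O)[C@@]1(C)CCC[C@@](C)(C(=O)OC(C)(C)C)[C@@H]1CC=O | intermediate
23 | tert-butyl 15-acetoxy-7β-hydroxy-17-oxolabdan-18-oate (5α-H, 8β-H, 9α-H, 10β-methyl, 13S; 7-OH and 8-CHO equatorial) | O=C[C@@H]1[C@@H](O)C[C@@H]2[C@](C)(CCC[C@@]2(C)C(=O)OC(C)(C)C)[C@H]1CC[C@H](C)CCOC(C)=O | intermediate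
24 | tert-butyl 15-acetoxy-7β-(methanesulfonyloxy)-17-oxolabdan-18-oate | O=C[C@@H]1[C@@H](OS(C)(=O)=O)C[C@@H]2[C@](C)(CCC[C@@]2(C)C(=O)OC(C)(C)C)[C@H]1CC[C@H](C)CCOC(C)=O | intermediate
25 | tert-butyl 15-acetoxy-17-oxolabd-7-en-18-oate (5α-H, 9α-H, 10β-methyl, 13S) | O=CC1=CC[C@@H]2[C@](C)(CCC[C@@]2(C)C(=O)OC(C)(C)C)[C@H]1CC[C@H](C)CCOC(C)=O | intermediate
26 | tert-butyl 15-acetoxy-17-hydroxylabd-7-en-18-oate (5α-H, 9α-H, 10β-methyl, 13S) | OCC1=CC[C@@H]2[C@](C)(CCC[C@@]2(C)C(=O)OC(C)(C)C)[C@H]1CC[C@H](C)CCOC(C)=O | intermediate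
27 | tert-butyl 15-acetoxy-17-[1-(2-nitrobenzenesulfonyl)hydrazinyl]labd-7-en-18-oate | NN(CC1=CC[C@@H]2[C@](C)(CCC[C@@]2(C)C(=O)OC(C)(C)C)[C@H]1CC[C@H](C)CCOC(C)=O)S(=O)(=O)c1ccccc1[N+](=O)[O-] | intermediate
28 | tert-butyl 15-acetoxy-17-diazenyllabd-7-en-18-oate | N=NCC1=CC[C@@H]2[C@](C)(CCC[C@@]2(C)C(=O)OC(C)(C)C)[C@H]1CC[C@H](C)CCOC(C)=O | intermediate
29 | tert-butyl 15-acetoxylabd-8(17)-en-18-oate (5α-H, 9α-H, 10β-methyl, 13S) | C=C1CC[C@@H]2[C@](C)(CCC[C@@]2(C)C(=O)OC(C)(C)C)[C@H]1CC[C@H](C)CCOC(C)=O | intermediate
30 | trimethylsilyl 15-acetoxylabd-8(17)-en-18-oate | C=C1CC[C@@H]2[C@](C)(CCC[C@@]2(C)C(=O)O[Si](C)(C)C)[C@H]1CC[C@H](C)CCOC(C)=O | intermediate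
31 | (4R,5R,9S,10R,13S)-15-acetoxylabd-8(17)-en-18-oic acid (CNP0401865.1) | C=C1CC[C@@H]2[C@](C)(CCC[C@@]2(C)C(=O)O)[C@H]1CC[C@H](C)CCOC(C)=O | target

**Step count**
Total: 19 steps. Longest linear sequence: 15 steps (steps 1, 2, 4–11, 15–19).

**Steps most likely to fail**

1. Step 15. The enal may be attacked on both faces of its β-carbon, so that C9 forms without useful bias; attack on the axial face of C10 is a lesser risk. The fallback sets C9 by equilibration next to a ketone. It sets out from enal 25, carried as the C9-epimer mixture. Conjugate hydrosilylation (Et3SiH, RhCl(PPh3)3, benzene, 50 °C) should give the triethylsilyl enol ether F1. Ozonolysis (O3, CH2Cl2, −78 °C; Me2S) removes C17 and gives the 8-oxo-17-nor ketone F2, which DBU in CH2Cl2 should equilibrate to the epimer with the equatorial side chain (9α-H). Lombardo methylenation (Zn, CH2Br2, TiCl4, THF–CH2Cl2) then comes back to the route at 29.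

2. Step 4. The β,β-disubstituted enal lies outside the usual dienophile range of the catalyst, so enantiofacial discrimination may be low, and ester-directed regiochemistry may compete. An inverted sense would be met with the antipodal catalyst. The fallback is a kinetic resolution. It sets out from alcohol 12 obtained in low enantiomeric purity. Lipase acylation (Candida antarctica lipase B, vinyl acetate, tert-butyl methyl ether, 35 °C) should acylate the (3R)-carbinol, the enantiomer favoured by the empirical rule for lipases and secondary alcohols, to give the acetate F3, which is separated from the unreacted antipode. Methanolysis (K2CO3, MeOH) comes back to the route at enantiopure 12.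

3. Step 18. The Mitsunobu substitution at the allylic carbinol next to the substituted C9 may be slow, so that the sulfonylhydrazide decomposes before it is alkylated. The fallback is a palladium-catalysed formate reduction. It sets out from allylic alcohol 26, which is converted to the allylic methyl carbonate F4 (ClCO2Me, pyridine, CH2Cl2, 0 °C). Treatment with Pd(OAc)2, PBu3, HCO2H and Et3N in THF at 40 °C forms zerovalent palladium in the flask and should deliver hydride to the more substituted allyl terminus (C7), giving the exocyclic alkene and coming back to the route at 29.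

**Further compounds**
F1 | step 15 | tert-butyl 15-acetoxy-17-(triethylsilyloxy)labd-8(17)-en-18-oate (C9 epimers, enol ether isomers) | CC[Si](CC)(CC)OC=C1CC[C@@H]2[C@](C)(CCC[C@@]2(C)C(=O)OC(C)(C)C)C1CC[C@H](C)CCOC(C)=O
F2 | step 15 | tert-butyl 15-acetoxy-8-oxo-17-norlabdan-18-oate (9α-H after equilibration) | O=C1CC[C@@H]2[C@](C)(CCC[C@@]2(C)C(=O)OC(C)(C)C)[C@H]1CC[C@H](C)CCOC(C)=O
F3 | step 4 | tert-butyl (1R,2S,3R)-3-acetoxy-2-(2,2-dimethoxyethyl)-1-methylcyclohexane-1-carboxylate | COC(OC)C[C@@H]1[C@H](OC(C)=O)CCC[C@@]1(C)C(=O)OC(C)(C)C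
F4 | step 18 | tert-butyl 15-acetoxy-17-[(methoxycarbonyl)oxy]labd-7-en-18-oate | COC(=O)OCC1=CC[C@@H]2[C@](C)(CCC[C@@]2(C)C(=O)OC(C)(C)C)[C@H]1CC[C@H](C)CCOC(C)=O
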